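The runs were computed from invented constants; noise was put on by code.

The flask came up first.

| flask | starting material | acid | protic impurity | remark | time |
|---|---|---|---|---|---|
| alder | 10 mM | 2 mM | 20 mM | run made earlier |  |
| oak | 40 mM | 2 mM | 20 mM | run made earlier |  |
| larch | 20 mM | 2 mM | 30 mM | run made earlier |  |
| flask | 20 mM | 2.00 mM | 20.0 mM |  | 80 min |

| run | time / min | starting material / % | target / % |
|---|---|---|---|
| alder | 6.00 | 94.9 | 4.4 |
| alder | 12.0 | 91.0 | 7.2 |
| alder | 25.0 | 80.7 | 18.5 |
| alder | 40.0 | 72.2 | 26.7 |
| alder | 80.0 | 51.4 | 43.6 |
| oak | 8.00 | 94.6 | 7.2 |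
| oak | 20.0 | 83.2 | 14.1 |
| oak | 40.0 | 71.5 | 23.5 |
| oak | 60.0 | 60.8 | 34.2 |
| oak | 80.0 | 51.0 | 44.3 |
| larch | 8.00 | 92.3 | 6.0 |
| larch | 20.0 | 83.3 | 12.6 |
| larch | 40.0 | 72.8 | 25.3 |
| larch | 60.0 | 59.4 | 35.1 |
| larch | 80.0 | 50.0 | 43.6 |

(standard deviation of a reading: 1 percentage point)

- acid is the free proton; pH is minus the decimal logarithm of its molar concentration
- the earlier runs were read with a standard deviation of 1 percentage point
- steps under discussion: weak acid -> by-product carried off; starting material -> weak acid + target; starting material + acid -> weak acid + acid + target; weak acid <-> conjugate base + acid; starting material + protic impurity -> quenched substrate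

* part of the starting material that has reacted at 80 min
* pH of the solution at 80 min

The forecaster put the reacted part at 49.7%, with a range of 47.5% to 52%. The forecaster put the pH at 2.65, with a range of 2.1 to 2.72. The argument on the pH ran: “the absence of any acceleration, even at 40 mM, means the weak acid released adds little free proton”.

The secretary, who writes these minutes, then wrote a balance for the acid. It is the reagent charged in the smaller amount, 2.00 mM against 20 mM of starting material. The catalysed step under discussion gives back the acid it takes. So the catalysed step adds no free acid itself, but the weak acid it forms can add some by giving conjugate base and acid. If that gain stays small, the loss of starting material is pseudo-first-order.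

The secretary therefore proposed a working half-life: the time in which any amount of starting material falls to 0.5 of itself at this acid charge. The runs began at 10 mM, 40 mM and 20 mM. At 80.0 min they kept 51.4%, 51.0% and 50.0%. Averaged, these readings give 81.9 min. The flask has the acid charge of the runs, so the secretary counted 0.977 half-lives and expected 49.2% reacted. That is slightly below the forecast.

The flask gives 48.1% reacted and a pH of 2.70.

    weak acid → by-product carried off (k = 0.0270 min⁻¹)
    starting material → weak acid + target (k = 5.70 × 10⁻⁴ min⁻¹)
    starting material + acid → weak acid + acid + target (k = 3.40 M⁻¹ min⁻¹)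
    weak acid ⇌ conjugate base + acid, settled at all times (K = 1.00 × 10⁻⁶ M)
    starting material + protic impurity → quenched substrate (k = 0.0420 M⁻¹ min⁻¹)

At 80.0 min the flask still holds 100% of its acid charge, beside 0.00158 mM of conjugate base. The half-life count stood 1.1 percentage points above the flask. The same flask read at 2.5 h is 1.83 half-lives, so the count gives 71.9% reacted. That flask gave 70.7%.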